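**Retrosynthetic overview**
- C11–OOH is made last, by aerobic radical C–H hydroperoxidation of the γ-isopropyl enone. The ring C=O comes from the carbinol left by the enzymatic diol.
- Both oxiranes close in one DBU/t-BuOOH operation from a ring bromohydrin that carries an α-methylene dienone side chain. The methylene carbon is formaldehyde.
- Key disconnection: the ring–side-chain bond C5–C7. The α-acyl radical of 5-methylhex-3-en-2-one adds intermolecularly to the free diene terminus of toluene cis-dihydrodiol mono-isovalerate, anti to its two oxygens.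
- The carbocycle is not built. It is toluene, dearomatised by toluene dioxygenase, and its C6–O stereocentre relays to C5, then to C2/C3 and C7.
- Ring order: six-membered ring (from toluene) → C2–C3 oxirane → C7–C14 oxirane.

Assumption (numbering used below): C1 = ring C=O, C2 = C(CH3), C3 = oxirane CH, C4 = CH2, C5 = CH bearing the side chain, C6 = CH–O-acyl, C7 = quaternary oxirane carbon, C14 = its CH2, C8 = side-chain C=O, C9=C10, C11 = C(CH3)2; α = face of the C6 oxygen, β = face of the side chain; paraformaldehyde is counted as formaldehyde and the recombinant dioxygenase strain as a catalyst.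

**Step 1**
Reactants: 1 toluene
Product: 2 (1S,2R)-3-methylcyclohexa-3,5-diene-1,2-diol
Conditions: E. coli JM109(pDTG601A) whole cells (toluene dioxygenase), glucose, air, phosphate buffer pH 7.2, 30 °C; EtOAc extraction
Reagents that add atoms: dioxygen O=O
Why: Enzymatic arene cis-dihydroxylation (toluene dioxygenase, Gibson-type whole-cell oxidation) adds O2 suprafacially across the 2,3-bond of toluene and is known to give only the (1S,2R)-diol (>98 % ee), which fixes the S configuration of C6 of the target and places a temporary cis-carbinol at C1.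

**Step 2**
Reactants: 2 (1S,2R)-3-methylcyclohexa-3,5-diene-1,2-diol; 3 3-methylbutanoyl chloride (isovaleryl chloride)
Product: 4 (1S,6R)-6-hydroxy-5-methylcyclohexa-2,4-dien-1-yl 3-methylbutanoate
Conditions: 3 (1.0 equiv), pyridine, CH2Cl2, −30 → 0 °C; used promptly
Reagents that add atoms: none
Why: Kinetically controlled mono-O-acylation (Einhorn conditions) goes to the hydroxyl remote from the ring methyl because the other one is flanked by that methyl group, as in the known distal-selective silylations and acylations of 3-substituted dihydrodiols, while no stereocentre is touched and the cold, acid-free medium suppresses aromatisation.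

**Step 3**
Reactants: 5 (E)-5-methylhex-3-en-2-one
Product: 8 (E)-1-bromo-5-methylhex-3-en-2-one, via lithium dienolate 6 (not isolated), via silyl dienol ether 7 (not isolated)
Conditions: LDA, THF, −78 °C; TMSCl; then NBS, −78 → 0 °C (one pot)
Reagents that add atoms: N-bromosuccinimide O=C1CCC(=O)N1Br
Why: Kinetic α'-deprotonation of the methyl ketone, O-silylation and electrophilic bromination of the 2-silyloxydiene at its terminal CH2 (silyl enol ether halogenation) give the bromomethyl enone without touching the E-alkene or the γ-CH.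

**Step 4 (key step)**
Reactants: 4 (1S,6R)-6-hydroxy-5-methylcyclohexa-2,4-dien-1-yl 3-methylbutanoate; 8 (E)-1-bromo-5-methylhex-3-en-2-one
Product: 9 (1S,2R,6S)-2-hydroxy-3-methyl-6-[(3E)-5-methyl-2-oxohex-3-en-1-yl]cyclohex-3-en-1-yl 3-methylbutanoate
Conditions: Ru(bpy)3(PF6)2 (1 mol %), Hantzsch ester (1.5 equiv), 2,6-lutidine (1.2 equiv), degassed MeCN (0.5 M in 4), 455 nm LEDs, 5 °C, 8 (2 equiv) by syringe pump over 4 h
Reagents that add atoms: none
Why: Proposed new method: reductive photoredox Giese-type hydroalkylation of an unprotected arene cis-dihydrodiol ester, in which Ru(I) cleaves the C–Br bond of 8, the electrophilic α-acyl radical adds to the electron-rich diene at its only unsubstituted terminus C5 (giving the more substituted C4–C3–C2 allyl radical) from the β face opposite the pseudoaxial C1–OH and the C6 ester, which sets C5 trans to C6–O, and the allyl radical takes H from the Hantzsch ester at its less hindered end C4 so that the C2=C3 alkene remains; the closest known reactions are photoredox additions of α-bromocarbonyls to 1,3-dienes, radical cyclisations onto dihydrodiol dienes and the radical 1,4-polymerisation of cis-dihydrocatechol diesters, and Ru(bpy)3 (triplet energy about 46 kcal/mol) is chosen because it cannot sensitise the cyclohexadiene.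

**Step 5**
Reactants: 9 (1S,2R,6S)-2-hydroxy-3-methyl-6-[(3E)-5-methyl-2-oxohex-3-en-1-yl]cyclohex-3-en-1-yl 3-methylbutanoate; 10 formaldehyde (as paraformaldehyde)
Product: 12 (1S,2R,6S)-2-hydroxy-3-methyl-6-[(4E)-6-methyl-3-oxohepta-1,4-dien-2-yl]cyclohex-3-en-1-yl 3-methylbutanoate, via Mannich base 11 (not isolated)
Conditions: (CH2O)n (4 equiv), i-Pr2NH·TFA (1 equiv), TFA (10 mol %), THF, 65 °C
Reagents that add atoms: none
Why: Mannich-type α-methylenation (aminomethylation, then β-elimination of the hindered amine) can only occur at C7, the sole enolisable α-CH2 of the single ketone present, and creates no stereocentre.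

**Step 6**
Reactants: 12 (1S,2R,6S)-2-hydroxy-3-methyl-6-[(4E)-6-methyl-3-oxohepta-1,4-dien-2-yl]cyclohex-3-en-1-yl 3-methylbutanoate
Product: 13 (1S,2S,3R,4R,6S)-4-bromo-2,3-dihydroxy-3-methyl-6-[(4E)-6-methyl-3-oxohepta-1,4-dien-2-yl]cyclohexyl 3-methylbutanoate
Conditions: NBS (1.05 equiv), acetone–H2O 4:1, 0 °C, dark
Reagents that add atoms: N-bromosuccinimide O=C1CCC(=O)N1Br; water O
Why: Bromohydrin formation on the only electron-rich alkene (both enone C=C bonds are inert to NBS) is decided after reversible bromonium formation, because only the α-bromonium ion can be opened by water at the tertiary C2 (Markovnikov) in a trans-diaxial (Fürst–Plattner) sense in the half-chair with equatorial C5/C6 substituents, which gives 2β-OH/3α-Br as in the limonene trans-diaxial bromohydrin case and so programmes the β-oxirane that neither OH-directed nor nucleophilic epoxidation would deliver.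

**Step 7**
Reactants: 13 (1S,2S,3R,4R,6S)-4-bromo-2,3-dihydroxy-3-methyl-6-[(4E)-6-methyl-3-oxohepta-1,4-dien-2-yl]cyclohexyl 3-methylbutanoate
Product: 15 (1R,2S,3S,4R,6S)-2-hydroxy-1-methyl-4-{(2R)-2-[(2E)-4-methylpent-2-enoyl]oxiran-2-yl}-7-oxabicyclo[4.1.0]heptan-3-yl 3-methylbutanoate, via ring-epoxide dienone 14 (not isolated)
Conditions: DBU (2.5 equiv), t-BuOOH (5.5 M in decane, 1.5 equiv), CH2Cl2, −20 → 0 °C
Reagents that add atoms: tert-butyl hydroperoxide CC(C)(C)OO
Why: DBU first closes the antiperiplanar bromohydrin by intramolecular SN2 (inversion at C3, β-oxirane 14) and then mediates a Weitz–Scheffer epoxidation in which t-BuOO– adds only to the unhindered C14 methylene (the β-isopropyl C9=C10 enone is far slower) and the peroxy enolate closes in its A1,3-minimised rotamer (C5–H eclipsing C7=C8) on the face flanked by C4H2 and not by the acyloxy-bearing C6, which gives 7R (about 4:1 expected, minor epimer removed by chromatography).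

**Step 8**
Reactants: 15 (1R,2S,3S,4R,6S)-2-hydroxy-1-methyl-4-{(2R)-2-[(2E)-4-methylpent-2-enoyl]oxiran-2-yl}-7-oxabicyclo[4.1.0]heptan-3-yl 3-methylbutanoate
Product: 16 (1S,3S,4R,6S)-1-methyl-4-{(2R)-2-[(2E)-4-methylpent-2-enoyl]oxiran-2-yl}-2-oxo-7-oxabicyclo[4.1.0]heptan-3-yl 3-methylbutanoate
Conditions: Dess–Martin periodinane (1.5 equiv), NaHCO3, CH2Cl2, 0 °C → rt
Reagents that add atoms: none
Why: Dess–Martin oxidation converts the hindered axial C1 carbinol into the ketone under buffered, non-enolising conditions, so both oxiranes, the ester and C6 (already trans-diequatorial with C5) are unaffected.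

**Step 9**
Reactants: 16 (1S,3S,4R,6S)-1-methyl-4-{(2R)-2-[(2E)-4-methylpent-2-enoyl]oxiran-2-yl}-2-oxo-7-oxabicyclo[4.1.0]heptan-3-yl 3-methylbutanoate
Product: 17 (1S,3S,4R,6S)-4-{(2R)-2-[(2E)-4-hydroperoxy-4-methylpent-2-enoyl]oxiran-2-yl}-1-methyl-2-oxo-7-oxabicyclo[4.1.0]heptan-3-yl 3-methylbutanoate (CNP0131119.1)
Conditions: N-hydroxyphthalimide (20 mol %), V-70 (5 mol %), O2 (1 atm), MeCN, 35 °C, dark; stopped at about 60 % conversion, 16 recycled
Reagents that add atoms: dioxygen O=O
Why: Proposed new method: late-stage NHPI-catalysed aerobic C–H hydroperoxidation (radical-chain autoxidation), in which the phthalimide-N-oxyl radical abstracts the weakest C–H of 16 (tertiary, allylic and vinylogously α to C8=O, about 80 kcal/mol), the delocalised radical carries no spin on C8 so neither oxirane opens, triplet O2 adds at the tertiary γ-terminus C11 so that the E-enone stays conjugated, and the peroxyl radical takes H from NHPI; the closest known reactions are NHPI/O2 hydroperoxidation of cumene-type and allylic tertiary C–H bonds and γ-C–H abstraction from enones by peroxyl radicals.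

**Compound list**
1 | toluene | Cc1ccccc1 | starting material
2 | (1S,2R)-3-methylcyclohexa-3,5-diene-1,2-diol | O[C@@H]1[C@H](O)C(C)=CC=C1 | intermediate
3 | 3-methylbutanoyl chloride | CC(C)CC(=O)Cl | starting material
4 | (1S,6R)-6-hydroxy-5-methylcyclohexa-2,4-dien-1-yl 3-methylbutanoate | CC(C)CC(=O)O[C@@H]1[C@H](O)C(C)=CC=C1 | intermediate
5 | (E)-5-methylhex-3-en-2-one | CC(=O)/C=C/C(C)C | starting material
6 | lithium (E)-5-methylhexa-1,3-dien-2-olate | [Li+].C=C([O-])/C=C/C(C)C | intermediate
7 | (E)-trimethyl[(5-methylhexa-1,3-dien-2-yl)oxy]silane | C=C(O[Si](C)(C)C)/C=C/C(C)C | intermediate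
8 | (E)-1-bromo-5-methylhex-3-en-2-one | BrCC(=O)/C=C/C(C)C | intermediate
9 | (1S,2R,6S)-2-hydroxy-3-methyl-6-[(3E)-5-methyl-2-oxohex-3-en-1-yl]cyclohex-3-en-1-yl 3-methylbutanoate | CC(C)CC(=O)O[C@@H]1[C@H](O)C(C)=CC[C@H]1CC(=O)/C=C/C(C)C | intermediate
10 | formaldehyde (used as paraformaldehyde) | C=O | starting material
11 | Mannich base of 9, C7–CH2N(i-Pr)2, C7 epimers | CC(C)CC(=O)O[C@@H]1[C@H](O)C(C)=CC[C@H]1C(CN(C(C)C)C(C)C)C(=O)/C=C/C(C)C | intermediate
12 | (1S,2R,6S)-2-hydroxy-3-methyl-6-[(4E)-6-methyl-3-oxohepta-1,4-dien-2-yl]cyclohex-3-en-1-yl 3-methylbutanoate | CC(C)CC(=O)O[C@@H]1[C@H](O)C(C)=CC[C@H]1C(=C)C(=O)/C=C/C(C)C | intermediate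
13 | (1S,2S,3R,4R,6S)-4-bromo-2,3-dihydroxy-3-methyl-6-[(4E)-6-methyl-3-oxohepta-1,4-dien-2-yl]cyclohexyl 3-methylbutanoate | CC(C)CC(=O)O[C@@H]1[C@H](O)[C@@](C)(O)[C@H](Br)C[C@H]1C(=C)C(=O)/C=C/C(C)C | intermediate
14 | (1R,2S,3S,4S,6S)-2-hydroxy-1-methyl-4-[(4E)-6-methyl-3-oxohepta-1,4-dien-2-yl]-7-oxabicyclo[4.1.0]heptan-3-yl 3-methylbutanoate | CC(C)CC(=O)O[C@@H]1[C@H](O)[C@@]2(C)O[C@H]2C[C@H]1C(=C)C(=O)/C=C/C(C)C | intermediate
15 | (1R,2S,3S,4R,6S)-2-hydroxy-1-methyl-4-{(2R)-2-[(2E)-4-methylpent-2-enoyl]oxiran-2-yl}-7-oxabicyclo[4.1.0]heptan-3-yl 3-methylbutanoate | CC(C)CC(=O)O[C@@H]1[C@H](O)[C@@]2(C)O[C@H]2C[C@H]1[C@]1(C(=O)/C=C/C(C)C)CO1 | intermediate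
16 | (1S,3S,4R,6S)-1-methyl-4-{(2R)-2-[(2E)-4-methylpent-2-enoyl]oxiran-2-yl}-2-oxo-7-oxabicyclo[4.1.0]heptan-3-yl 3-methylbutanoate | CC(C)CC(=O)O[C@@H]1C(=O)[C@@]2(C)O[C@H]2C[C@H]1[C@]1(C(=O)/C=C/C(C)C)CO1 | intermediate
17 | (1S,3S,4R,6S)-4-{(2R)-2-[(2E)-4-hydroperoxy-4-methylpent-2-enoyl]oxiran-2-yl}-1-methyl-2-oxo-7-oxabicyclo[4.1.0]heptan-3-yl 3-methylbutanoate | CC(C)CC(=O)O[C@@H]1C(=O)[C@@]2(C)O[C@H]2C[C@H]1[C@]1(C(=O)/C=C/C(C)(C)OO)CO1 | target

**Step count**
Total step count: 9. Longest linear sequence: 8 (steps 1, 2, 4, 5, 6, 7, 8, 9). Step 3 is the side branch.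

**Steps most likely to fail**

Step 4. The risks are aromatisation or dimerisation of the dienyl ester, simple reduction of 8, H-abstraction from the doubly activated C6–H, and a modest facial ratio. The fallback sets out from 2 and comes back at 9, and it makes the C–C bond before the acylation on a rigid diene that cannot lose a carboxylic acid. Compound 2 is ketalised (2,2-dimethoxypropane, cat. PPTS) to the acetonide (3aR,7aS)-2,2,4-trimethyl-3a,7a-dihydro-1,3-benzodioxole F1. The radical from 8 is added to F1, whose cis-fused dioxolane closes the α face completely, to give the acetonide adduct (3E)-5-methyl-1-[(3aS,4S,7aR)-2,2,7-trimethyl-3a,4,5,7a-tetrahydro-1,3-benzodioxol-4-yl]hex-3-en-2-one F2. Aqueous acetic acid then frees the diol (3E)-1-[(1S,5R,6S)-5,6-dihydroxy-4-methylcyclohex-3-en-1-yl]-5-methylhex-3-en-2-one F3. Kinetic acylation with 3/pyridine at the equatorial C6–OH gives 9, because the C1–OH is pseudoaxial and flanked by the C2 methyl.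

Step 7. The risk is that substrate control at the acyclic quaternary C7 turns out low or reversed. The fallback sets out from 13 and comes back at 16, and it replaces nucleophilic epoxidation by reagent-controlled electrophilic epoxidation.
- Compound 13 is treated with DBU alone and 14 is isolated.
- (R)-Me-CBS/catecholborane reduces C8=O, with the α-branched alkenyl group acting as the large group, to the bis-allylic alcohol (1R,2S,3S,4S,6S)-2-hydroxy-4-[(3S,4E)-3-hydroxy-6-methylhepta-1,4-dien-2-yl]-1-methyl-7-oxabicyclo[4.1.0]heptan-3-yl 3-methylbutanoate F4.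
- Sharpless epoxidation (Ti(OiPr)4, L-(+)-DIPT, t-BuOOH, 4 Å MS, −20 °C) is matched for C7=C14 and mismatched for C9=C10 at an 8S carbinol. It gives the epoxy diol (1R,2S,3S,4R,6S)-2-hydroxy-4-{(2R)-2-[(1S,2E)-1-hydroxy-4-methylpent-2-en-1-yl]oxiran-2-yl}-1-methyl-7-oxabicyclo[4.1.0]heptan-3-yl 3-methylbutanoate F5.
- Excess Dess–Martin periodinane oxidises both carbinols at once to 16.

Step 9. The risks are a sluggish chain because the γ-C–H is polarity-deactivated, competing C–H sites, and decay of the hydroperoxide. The fallback sets out from 16 and comes back at 17, and it separates C–H cleavage from C–O formation. Wohl–Ziegler bromination (NBS, AIBN, PhCF3, 80 °C) gives the tertiary allylic bromide (1S,3S,4R,6S)-4-{(2R)-2-[(2E)-4-bromo-4-methylpent-2-enoyl]oxiran-2-yl}-1-methyl-2-oxo-7-oxabicyclo[4.1.0]heptan-3-yl 3-methylbutanoate F6. Silver-assisted perhydrolysis (ethereal H2O2, AgOCOCF3, Et2O, 0 °C) then converts F6 into 17.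

**Further compounds**
F1 | step 4 | (3aR,7aS)-2,2,4-trimethyl-3a,7a-dihydro-1,3-benzodioxole | CC1(C)O[C@@H]2[C@H](O1)C(C)=CC=C2
F2 | step 4 | (3E)-5-methyl-1-[(3aS,4S,7aR)-2,2,7-trimethyl-3a,4,5,7a-tetrahydro-1,3-benzodioxol-4-yl]hex-3-en-2-one | CC1(C)O[C@@H]2[C@H](O1)C(C)=CC[C@H]2CC(=O)/C=C/C(C)C
F3 | step 4 | (3E)-1-[(1S,5R,6S)-5,6-dihydroxy-4-methylcyclohex-3-en-1-yl]-5-methylhex-3-en-2-one | O[C@@H]1[C@H](O)C(C)=CC[C@H]1CC(=O)/C=C/C(C)C
F4 | step 7 | (1R,2S,3S,4S,6S)-2-hydroxy-4-[(3S,4E)-3-hydroxy-6-methylhepta-1,4-dien-2-yl]-1-methyl-7-oxabicyclo[4.1.0]heptan-3-yl 3-methylbutanoate | CC(C)CC(=O)O[C@@H]1[C@H](O)[C@@]2(C)O[C@H]2C[C@H]1C(=C)[C@@H](O)/C=C/C(C)C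
F5 | step 7 | (1R,2S,3S,4R,6S)-2-hydroxy-4-{(2R)-2-[(1S,2E)-1-hydroxy-4-methylpent-2-en-1-yl]oxiran-2-yl}-1-methyl-7-oxabicyclo[4.1.0]heptan-3-yl 3-methylbutanoate | CC(C)CC(=O)O[C@@H]1[C@H](O)[C@@]2(C)O[C@H]2C[C@H]1[C@]1([C@@H](O)/C=C/C(C)C)CO1
F6 | step 9 | (1S,3S,4R,6S)-4-{(2R)-2-[(2E)-4-bromo-4-methylpent-2-enoyl]oxiran-2-yl}-1-methyl-2-oxo-7-oxabicyclo[4.1.0]heptan-3-yl 3-methylbutanoate | CC(C)CC(=O)O[C@@H]1C(=O)[C@@]2(C)O[C@H]2C[C@H]1[C@]1(C(=O)/C=C/C(C)(C)Br)CO1
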